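**Plan**

Ring numbering: C1 (=C15H2), C2, C3, C4=C5(Me), C6, C7, C8 (isopropenyl), C9 (OAc), C10=C11 (C20H2OAc), C12, C13, C14 (OH). C13 is β to the C14 hydroxyl and C12 is allylic to C10=C11, so C12–C13 is the bond formed when an allylic sulfonyl carbanion opens a terminal C13–C14 epoxide.
Retrosynthesis: cut C12–C13 (the ring), then C8–C9 (anti-allylboration of a sulfonyl enal), then C2–C3 (allylic alkylation of a glycerate-derived keto sulfone); the eastern C9–C12/C20 piece comes from a Morita–Baylis–Hillman adduct and sulfinate.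
Forward: allylboronate 12 (steps 1–7) and enal 20 (steps 8–13) are joined at C8–C9 (step 14), the acetonide becomes the epoxide (steps 15–17), the single 14-membered ring closes in step 18, and desulfonylation plus exchange of silyl groups for acetates finish the route (steps 19–23).
Stereochemistry: C14 comes from methyl (R)-glycerate acetonide, its C–O bond never being broken; C8 and C9 are set together in the catalyst-controlled anti-allylboration; 4E comes from geranyl acetate; the C10=C11 geometry comes from the stereoselective sulfinate displacement.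

Key step: step 18

Remark: open-chain intermediates 21–27 carry the ring numbering (chain C13–C14–C1(=C15H2)–C2…C11(C20)–C12); the sulfone-bearing carbons (C2 of 8, C12 of 28, 29 and 30) form as epimer mixtures and are left unspecified because desulfonylation erases them.

**Route**

Step 1
Reactants: 1 geranyl acetate
Product: 2 (2E,6E)-8-hydroxy-3,7-dimethylocta-2,6-dien-1-yl acetate
Conditions: SeO2 (0.1 equiv), t-BuOOH (70% aq., 3 equiv), salicylic acid (0.1 equiv), CH2Cl2, rt
Reagents that add atoms: tert-butyl hydroperoxide, CC(C)(C)OO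
Why: Riley-type allylic oxidation with catalytic SeO2 should attack the terminal trisubstituted alkene, which is more electron-rich than the acetate-bearing one, and its ene/[2,3]-sigmatropic sequence delivers oxygen to the (E)-methyl group, giving the (E)-allylic alcohol that later becomes the (E)-allylboronate.

Step 2
Reactants: 3 methyl (R)-2,2-dimethyl-1,3-dioxolane-4-carboxylate; 4 methyl phenyl sulfone
Product: 6 (R)-1-(2,2-dimethyl-1,3-dioxolan-4-yl)-2-(phenylsulfonyl)ethan-1-one, via (phenylsulfonyl)methyllithium 5 (not isolated)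
Conditions: 4 (2.2 equiv), n-BuLi (2.2 equiv), THF, −78 °C → 0 °C; then 3, −78 °C → rt; aq. NH4Cl
Reagents that add atoms: none
Why: Claisen-type acylation of an α-sulfonyl carbanion by an ester gives the β-keto sulfone, and its immediate deprotonation by the second equivalent of 5 should block over-addition and shield the dioxolane stereocentre from enolisation.

Step 3
Reactants: 2 (2E,6E)-8-hydroxy-3,7-dimethylocta-2,6-dien-1-yl acetate; 6 (R)-1-(2,2-dimethyl-1,3-dioxolan-4-yl)-2-(phenylsulfonyl)ethan-1-one
Product: 8 (4E,8E)-1-[(4R)-2,2-dimethyl-1,3-dioxolan-4-yl]-10-hydroxy-5,9-dimethyl-2-(phenylsulfonyl)deca-4,8-dien-1-one (C2 epimers), via keto sulfone sodium enolate 7 (not isolated)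
Conditions: 6 (1.3 equiv), NaH (1.3 equiv), THF, 0 °C; then 2, Pd(PPh3)4 (5 mol %), THF, rt → 50 °C
Reagents that add atoms: none
Why: In this Tsuji–Trost allylic alkylation zerovalent palladium ionises only the allylic acetate (the free allylic alcohol is inert), and the soft, bulky enolate should attack the primary terminus of the syn π-allyl complex, forming C2–C3 with the 4E geometry retained and an inconsequential epimer mixture at the sulfonyl carbon.

Step 4
Reactants: 8 (4E,8E)-1-[(4R)-2,2-dimethyl-1,3-dioxolan-4-yl]-10-hydroxy-5,9-dimethyl-2-(phenylsulfonyl)deca-4,8-dien-1-one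
Product: 9 (4E,8E)-1-[(4R)-2,2-dimethyl-1,3-dioxolan-4-yl]-10-hydroxy-5,9-dimethyldeca-4,8-dien-1-one
Conditions: aluminium amalgam (Al/Hg), THF/H2O (9:1), 0 °C → rt
Reagents that add atoms: none
Why: Reductive desulfonylation of a β-keto sulfone by aluminium amalgam is a standard C–S cleavage that runs near neutrality and should leave the α-alkoxy ketone stereocentre, the acetonide and the alkenes untouched.

Step 5
Reactants: 9 (4E,8E)-1-[(4R)-2,2-dimethyl-1,3-dioxolan-4-yl]-10-hydroxy-5,9-dimethyldeca-4,8-dien-1-one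
Product: 10 (2E,6E)-10-[(4S)-2,2-dimethyl-1,3-dioxolan-4-yl]-2,6-dimethylundeca-2,6,10-trien-1-ol
Conditions: Ph3PCH3Br (3.2 equiv), KN(SiMe3)2 (3 equiv), THF, 0 °C; then 9, −78 °C → rt
Reagents that add atoms: methyltriphenylphosphonium bromide, C[P+](c1ccccc1)(c1ccccc1)c1ccccc1.[Br-]
Why: Wittig methylenation installs the C1 methylidene, the excess ylide covering the free hydroxyl, and addition of the ketone to lithium-free ylide at low temperature should keep olefination faster than enolisation toward the dioxolane stereocentre (same spatial arrangement, descriptor now S by a priority change).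

Step 6
Reactants: 10 (2E,6E)-10-[(4S)-2,2-dimethyl-1,3-dioxolan-4-yl]-2,6-dimethylundeca-2,6,10-trien-1-ol
Product: 11 (2E,6E)-10-[(4S)-2,2-dimethyl-1,3-dioxolan-4-yl]-2,6-dimethylundeca-2,6,10-trien-1-yl acetate
Conditions: Ac2O, pyridine, DMAP (cat.), CH2Cl2, 0 °C → rt
Reagents that add atoms: acetic anhydride, CC(=O)OC(C)=O
Why: Routine DMAP-catalysed acetylation turns the primary allylic alcohol into the leaving group needed for catalytic borylation.

Step 7
Reactants: 11 (2E,6E)-10-[(4S)-2,2-dimethyl-1,3-dioxolan-4-yl]-2,6-dimethylundeca-2,6,10-trien-1-yl acetate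
Product: 12 2-[(2E,6E)-10-((4S)-2,2-dimethyl-1,3-dioxolan-4-yl)-2,6-dimethylundeca-2,6,10-trien-1-yl]-4,4,5,5-tetramethyl-1,3,2-dioxaborolane
Conditions: B2pin2 (1.1 equiv), Ni(cod)2 (5 mol %), PCy3 (10 mol %), EtOAc, 60 °C
Reagents that add atoms: bis(pinacolato)diboron, CC1(C)OB(OC1(C)C)B1OC(C)(C)C(C)(C)O1
Why: Catalytic borylation of an allylic acetate (oxidative addition to zerovalent nickel, transmetalation with the diboron, reductive elimination) should give the linear primary allylboronate with the (E) geometry, which is both carried over from 11 and thermodynamically preferred, while the allylic dioxolane C–O bond is not ionised.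

Step 8
Reactants: 13 2,2-dimethoxyacetaldehyde; 14 methyl acrylate
Product: 15 methyl 3-hydroxy-4,4-dimethoxy-2-methylidenebutanoate (racemic)
Conditions: DABCO (0.5 equiv), 13 (60% aq.), 14 (3 equiv), 1,4-dioxane, rt
Reagents that add atoms: none
Why: The Morita–Baylis–Hillman reaction of an acrylate with a reactive, non-enolisable aldehyde in aqueous medium assembles C9–C12 and C20 in one step, and the racemic carbinol centre is destroyed in step 10.

Step 9
Reactants: 15 methyl 3-hydroxy-4,4-dimethoxy-2-methylidenebutanoate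
Product: 16 methyl 3-acetoxy-4,4-dimethoxy-2-methylidenebutanoate
Conditions: Ac2O, pyridine, DMAP (cat.), CH2Cl2, 0 °C
Reagents that add atoms: acetic anhydride, CC(=O)OC(C)=O
Why: Acetylation activates the Morita–Baylis–Hillman alcohol as an allylic leaving group.

Step 10
Reactants: 16 methyl 3-acetoxy-4,4-dimethoxy-2-methylidenebutanoate
Product: 17 methyl (Z)-4,4-dimethoxy-2-[(phenylsulfonyl)methyl]but-2-enoate
Conditions: PhSO2Na (1.2 equiv), DMF, rt
Reagents that add atoms: sodium benzenesulfinate, [Na+].[O-]S(=O)c1ccccc1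
Why: Sulfinate attacks through sulfur in an SN2′ displacement of acetate and should give the trisubstituted allyl sulfone with the acetal carbon trans to the ester and cis to CH2SO2Ph (Z), the geometry established for ester-derived adducts and the one C10=C11 of the target requires.

Step 11
Reactants: 17 methyl (Z)-4,4-dimethoxy-2-[(phenylsulfonyl)methyl]but-2-enoate
Product: 18 (Z)-4,4-dimethoxy-2-[(phenylsulfonyl)methyl]but-2-en-1-ol
Conditions: i-Bu2AlH (2.5 equiv), CH2Cl2, −78 °C; aq. potassium sodium tartrate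
Reagents that add atoms: none
Why: 1,2-Reduction of the enoate by i-Bu2AlH at low temperature should give the C20 allylic alcohol without touching the sulfone, the acetal or the alkene geometry.

Step 12
Reactants: 18 (Z)-4,4-dimethoxy-2-[(phenylsulfonyl)methyl]but-2-en-1-ol
Product: 19 tert-butyl{[(Z)-4,4-dimethoxy-2-((phenylsulfonyl)methyl)but-2-en-1-yl]oxy}diphenylsilane
Conditions: TBDPSCl, imidazole, DMF, rt
Reagents that add atoms: tert-butyl(chloro)diphenylsilane, CC(C)(C)[Si](Cl)(c1ccccc1)c1ccccc1
Why: Imidazole-promoted silylation gives the acid-stable tert-butyldiphenylsilyl ether that protects C20 through the acetal and acetonide cleavages ahead.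

Step 13
Reactants: 19 tert-butyl{[(Z)-4,4-dimethoxy-2-((phenylsulfonyl)methyl)but-2-en-1-yl]oxy}diphenylsilane
Product: 20 (Z)-4-[(tert-butyldiphenylsilyl)oxy]-3-[(phenylsulfonyl)methyl]but-2-enal
Conditions: PPTS (cat.), THF/H2O (4:1), rt
Reagents that add atoms: water, O
Why: Mild acid hydrolysis of the α,β-unsaturated dimethyl acetal should release the enal without cleaving the silyl ether or isomerising the double bond, and the enal is used at once.

Step 14
Reactants: 12 2-[(2E,6E)-10-((4S)-2,2-dimethyl-1,3-dioxolan-4-yl)-2,6-dimethylundeca-2,6,10-trien-1-yl]-4,4,5,5-tetramethyl-1,3,2-dioxaborolane; 20 (Z)-4-[(tert-butyldiphenylsilyl)oxy]-3-[(phenylsulfonyl)methyl]but-2-enal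
Product: 22 open-chain (4E,10Z,8R,9S,14S)-C9 alcohol (C8 isopropenyl; C20 OTBDPS; C12H2SO2Ph; C1 methylidene; 13,14-O-isopropylidene), via pinacol borate ester 21 (not isolated)
Conditions: 12 (1.3 equiv), (R)-3,3′-bis(2,4,6-triisopropylphenyl)-1,1′-binaphthyl-2,2′-diyl hydrogen phosphate [(R)-TRIP, 10 mol %], 4 Å MS, toluene, −30 °C → 0 °C; aqueous work-up
Reagents that add atoms: none
Why: In this chiral phosphoric acid-catalysed allylboration the closed chair transition state places C7 of the (E)-boronate equatorial and so gives the anti 8,9 relationship, while (R)-TRIP, hydrogen-bonded to a boronate oxygen and the formyl hydrogen, is expected to direct attack to the Re face of the enal as it does with simple aldehydes, giving 8R,9S independently of the remote dioxolane centre.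

Step 15
Reactants: 22 open-chain (8R,9S)-C9 alcohol
Product: 23 open-chain C9 tert-butyldimethylsilyl ether (C20 OTBDPS; C12H2SO2Ph; 13,14-O-isopropylidene)
Conditions: TBSOTf, 2,6-lutidine, CH2Cl2, −78 °C → 0 °C
Reagents that add atoms: tert-butyldimethylsilyl trifluoromethanesulfonate, CC(C)(C)[Si](C)(C)OS(=O)(=O)C(F)(F)F
Why: Silylation of the hindered secondary allylic alcohol with a silyl triflate and a non-nucleophilic base should give a TBS ether that survives the acid and base steps up to step 21.

Step 16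
Reactants: 23 open-chain C9 tert-butyldimethylsilyl ether
Product: 24 open-chain (14S)-13,14-diol (C9 OTBS; C20 OTBDPS; C12H2SO2Ph)
Conditions: PPTS (0.3 equiv), MeOH, 40 °C
Reagents that add atoms: none
Why: Acid-catalysed transacetalisation with methanol should remove the terminal isopropylidene acetal while the hindered secondary TBS ether and the primary TBDPS ether, both far less acid-labile, remain.

Step 17
Reactants: 24 open-chain (14S)-13,14-diol
Product: 26 open-chain (14S)-13,14-epoxide (C9 OTBS; C20 OTBDPS; C12H2SO2Ph; C1 methylidene), via primary tosylate 25 (not isolated)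
Conditions: TsCl (1.1 equiv), Et3N, Bu2SnO (2 mol %), CH2Cl2, 0 °C; then K2CO3, MeOH, 0 °C → rt
Reagents that add atoms: none
Why: Tin-catalysed sulfonylation through the stannylene acetal is selective for the primary hydroxyl of a 1,2-diol, and carbonate in methanol then closes the epoxide by intramolecular Williamson displacement at C13, so the C14–O bond and the C14 configuration are retained.

Step 18
Reactants: 26 open-chain (14S)-13,14-epoxide
Product: 29 14-membered C12 phenyl sulfone bearing the free (14R) hydroxyl (C9 OTBS; C20 OTBDPS; 4E; 10Z; C12 epimers), via C12 lithio sulfone 27 (not isolated), via C14 lithium alkoxide 28 (not isolated)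
Conditions: LiN(SiMe3)2 (2.2 equiv), THF, 26 added by syringe pump at −78 °C to a final 2 mM, then −78 °C → 0 °C (rt if needed); aq. NH4Cl
Reagents that add atoms: none
Why: The amide base removes the most acidic proton, at C12 between the sulfonyl group and C10=C11, and the allyl sulfonyl anion 27 attacks the epoxide CH2 (C13) by SN2, forming C12–C13 and releasing the C14 alkoxide 28. The closest known reaction type is the intramolecular alkylation of sulfone-stabilised carbanions by epoxides used to close macrocyclic terpenoid rings. The 14-membered ring closes in the endo mode of epoxide opening (14-endo-tet): both epoxide carbons become ring members and the oxygen stays on C14 as the free hydroxyl. No stereocentre of the target is created, since C14 keeps its C–O bond (14S in 26 becomes 14R in 29 by a priority change only) and C12 forms as an epimer mixture that step 20 erases. The step needs attack at C13 and not at allylic C14 or at the methylidene carbon (SN2′), bonding through the α-carbon of the allyl anion, and ring closure ahead of oligomerisation or 1,4-loss of the C9 silyloxy group; the unhindered primary carbon, a lithium counter-ion in THF without dipolar additives, the inherent α-selectivity of sulfonyl allyl anions, high dilution and low temperature are expected to secure these.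

Step 19
Reactants: 29 14-membered C12 phenyl sulfone bearing the free (14R) hydroxyl
Product: 30 14-membered C12 phenyl sulfone C14 2-methoxyprop-2-yl ether (C9 OTBS; C20 OTBDPS)
Conditions: 2-methoxypropene, PPTS (cat.), CH2Cl2, 0 °C
Reagents that add atoms: 2-methoxypropene, COC(C)=C
Why: Acid-catalysed addition of the C14 alcohol to the enol ether gives a base-stable mixed acetal that keeps the alkoxide from attacking the π-allyl complex of step 20 and distinguishes C14 from the two hydroxyls to be acetylated.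

Step 20
Reactants: 30 14-membered C12 phenyl sulfone C14 2-methoxyprop-2-yl ether
Product: 31 (4E,10E,8R,9S,14R)-macrocycle with C12H2 (C9 OTBS; C20 OTBDPS; C14 2-methoxyprop-2-yl ether)
Conditions: PdCl2(dppp) (10 mol %), LiBHEt3 (3 equiv), THF, 0 °C → rt
Reagents that add atoms: none
Why: In this palladium-catalysed hydride substitution of an allylic sulfone, zerovalent palladium formed in situ ionises the C12–S bond and hydride should be delivered to the less hindered terminus C12 of the π-allyl complex (C10 is shielded by the C9 silyloxy and C8 isopropenyl groups) faster than syn–anti isomerisation, so the position and geometry of C10=C11 are kept.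

Step 21
Reactants: 31 (4E,10E,8R,9S,14R)-macrocycle with C9 OTBS and C20 OTBDPS
Product: 32 macrocyclic C9,C20-diol C14 2-methoxyprop-2-yl ether
Conditions: Bu4NF (4 equiv), THF, rt → 40 °C
Reagents that add atoms: none
Why: Fluoride-mediated desilylation, driven by Si–F bond formation, should free the C9 and C20 hydroxyls while the base-stable mixed acetal keeps C14 masked.

Step 22
Reactants: 32 macrocyclic C9,C20-diol C14 2-methoxyprop-2-yl ether
Product: 33 macrocyclic C9,C20-diacetate C14 2-methoxyprop-2-yl ether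
Conditions: Ac2O, pyridine, DMAP (cat.), CH2Cl2, rt
Reagents that add atoms: acetic anhydride, CC(=O)OC(C)=O
Why: DMAP-catalysed acylation esterifies the primary C20 and the hindered secondary C9 alcohols, the only free hydroxyls present, with retention at C9.

Step 23
Reactants: 33 macrocyclic C9,C20-diacetate C14 2-methoxyprop-2-yl ether
Product: 34 target CNP0077636.1
Conditions: PPTS (cat.), MeOH, 0 °C → rt
Reagents that add atoms: none
Why: Acid-catalysed methanolysis of the very labile mixed acetal, under conditions too mild to transesterify or ionise the allylic acetates, should release the C14 alcohol and hence the target.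

**Compound list**

1 | geranyl acetate, (2E)-3,7-dimethylocta-2,6-dien-1-yl acetate | CC(C)=CCC/C(C)=C/COC(C)=O | starting material
2 | (2E,6E)-8-hydroxy-3,7-dimethylocta-2,6-dien-1-yl acetate | OC/C(C)=C/CC/C(C)=C/COC(C)=O | intermediate
3 | methyl (R)-2,2-dimethyl-1,3-dioxolane-4-carboxylate | COC(=O)[C@H]1COC(C)(C)O1 | starting material
4 | methyl phenyl sulfone | CS(=O)(=O)c1ccccc1 | starting material
5 | (phenylsulfonyl)methyllithium | [Li]CS(=O)(=O)c1ccccc1 | intermediate
6 | (R)-1-(2,2-dimethyl-1,3-dioxolan-4-yl)-2-(phenylsulfonyl)ethan-1-one | O=C(CS(=O)(=O)c1ccccc1)[C@H]2COC(C)(C)O2 | intermediate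
7 | sodium enolate of 6 | [Na+].[O-]C(=CS(=O)(=O)c1ccccc1)[C@H]2COC(C)(C)O2 | intermediate
8 | (4E,8E)-1-[(4R)-2,2-dimethyl-1,3-dioxolan-4-yl]-10-hydroxy-5,9-dimethyl-2-(phenylsulfonyl)deca-4,8-dien-1-one, C2 epimers | O=C(C(C/C=C(\C)CC/C=C(\C)CO)S(=O)(=O)c1ccccc1)[C@H]2COC(C)(C)O2 | intermediate
9 | (4E,8E)-1-[(4R)-2,2-dimethyl-1,3-dioxolan-4-yl]-10-hydroxy-5,9-dimethyldeca-4,8-dien-1-one | O=C(CC/C=C(\C)CC/C=C(\C)CO)[C@H]1COC(C)(C)O1 | intermediate
10 | (2E,6E)-10-[(4S)-2,2-dimethyl-1,3-dioxolan-4-yl]-2,6-dimethylundeca-2,6,10-trien-1-ol | C=C(CC/C=C(\C)CC/C=C(\C)CO)[C@H]1COC(C)(C)O1 | intermediate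
11 | (2E,6E)-10-[(4S)-2,2-dimethyl-1,3-dioxolan-4-yl]-2,6-dimethylundeca-2,6,10-trien-1-yl acetate | C=C(CC/C=C(\C)CC/C=C(\C)COC(C)=O)[C@H]1COC(C)(C)O1 | intermediate
12 | 2-[(2E,6E)-10-((4S)-2,2-dimethyl-1,3-dioxolan-4-yl)-2,6-dimethylundeca-2,6,10-trien-1-yl]-4,4,5,5-tetramethyl-1,3,2-dioxaborolane | C=C(CC/C=C(\C)CC/C=C(\C)CB1OC(C)(C)C(C)(C)O1)[C@H]2COC(C)(C)O2 | intermediate
13 | 2,2-dimethoxyacetaldehyde | COC(OC)C=O | starting material
14 | methyl acrylate | C=CC(=O)OC | starting material
15 | methyl 3-hydroxy-4,4-dimethoxy-2-methylidenebutanoate, racemic | C=C(C(=O)OC)C(O)C(OC)OC | intermediate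
16 | methyl 3-acetoxy-4,4-dimethoxy-2-methylidenebutanoate, racemic | C=C(C(=O)OC)C(OC(C)=O)C(OC)OC | intermediate
17 | methyl (Z)-4,4-dimethoxy-2-[(phenylsulfonyl)methyl]but-2-enoate | COC(OC)/C=C(/C(=O)OC)CS(=O)(=O)c1ccccc1 | intermediate
18 | (Z)-4,4-dimethoxy-2-[(phenylsulfonyl)methyl]but-2-en-1-ol | COC(OC)/C=C(/CO)CS(=O)(=O)c1ccccc1 | intermediate
19 | tert-butyl{[(Z)-4,4-dimethoxy-2-((phenylsulfonyl)methyl)but-2-en-1-yl]oxy}diphenylsilane | COC(OC)/C=C(/CO[Si](c1ccccc1)(c2ccccc2)C(C)(C)C)CS(=O)(=O)c3ccccc3 | intermediate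
20 | (Z)-4-[(tert-butyldiphenylsilyl)oxy]-3-[(phenylsulfonyl)methyl]but-2-enal | O=C/C=C(/CO[Si](c1ccccc1)(c2ccccc2)C(C)(C)C)CS(=O)(=O)c3ccccc3 | intermediate
21 | O-pinacolboryl ester of 22 | C=C(CC/C=C(\C)CC[C@H](C(=C)C)[C@@H](OB1OC(C)(C)C(C)(C)O1)/C=C(/CO[Si](c2ccccc2)(c3ccccc3)C(C)(C)C)CS(=O)(=O)c4ccccc4)[C@H]5COC(C)(C)O5 | intermediate
22 | open-chain (4E,10Z,8R,9S,14S)-C9 alcohol: C8 isopropenyl, C20 OTBDPS, C12H2SO2Ph, C1 methylidene, 13,14-O-isopropylidene | C=C(CC/C=C(\C)CC[C@H](C(=C)C)[C@@H](O)/C=C(/CO[Si](c1ccccc1)(c2ccccc2)C(C)(C)C)CS(=O)(=O)c3ccccc3)[C@H]4COC(C)(C)O4 | intermediate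
23 | C9 tert-butyldimethylsilyl ether of 22 | C=C(CC/C=C(\C)CC[C@H](C(=C)C)[C@@H](O[Si](C)(C)C(C)(C)C)/C=C(/CO[Si](c1ccccc1)(c2ccccc2)C(C)(C)C)CS(=O)(=O)c3ccccc3)[C@H]4COC(C)(C)O4 | intermediate
24 | open-chain (14S)-13,14-diol: C9 OTBS, C20 OTBDPS, C12H2SO2Ph | C=C(CC/C=C(\C)CC[C@H](C(=C)C)[C@@H](O[Si](C)(C)C(C)(C)C)/C=C(/CO[Si](c1ccccc1)(c2ccccc2)C(C)(C)C)CS(=O)(=O)c3ccccc3)[C@H](O)CO | intermediate
25 | C13 p-toluenesulfonate of 24 | C=C(CC/C=C(\C)CC[C@H](C(=C)C)[C@@H](O[Si](C)(C)C(C)(C)C)/C=C(/CO[Si](c1ccccc1)(c2ccccc2)C(C)(C)C)CS(=O)(=O)c3ccccc3)[C@H](O)COS(=O)(=O)c4ccc(C)cc4 | intermediate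
26 | open-chain (14S)-13,14-epoxide: C9 OTBS, C20 OTBDPS, C12H2SO2Ph, C1 methylidene (key-step precursor) | C=C(CC/C=C(\C)CC[C@H](C(=C)C)[C@@H](O[Si](C)(C)C(C)(C)C)/C=C(/CO[Si](c1ccccc1)(c2ccccc2)C(C)(C)C)CS(=O)(=O)c3ccccc3)[C@H]4CO4 | intermediate
27 | C12-lithiated 26 | C=C(CC/C=C(\C)CC[C@H](C(=C)C)[C@@H](O[Si](C)(C)C(C)(C)C)/C=C(/CO[Si](c1ccccc1)(c2ccccc2)C(C)(C)C)C([Li])S(=O)(=O)c3ccccc3)[C@H]4CO4 | intermediate
28 | C14 lithium alkoxide of 29 | C=C1CC/C=C(\C)CC[C@H](C(=C)C)[C@@H](O[Si](C)(C)C(C)(C)C)/C=C(/CO[Si](c2ccccc2)(c3ccccc3)C(C)(C)C)C(S(=O)(=O)c4ccccc4)C[C@H]1O[Li] | intermediate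
29 | 14-membered C12 phenyl sulfone with free (14R) hydroxyl: C9 OTBS, C20 OTBDPS, 4E, 10Z, C12 epimers (key-step product) | C=C1CC/C=C(\C)CC[C@H](C(=C)C)[C@@H](O[Si](C)(C)C(C)(C)C)/C=C(/CO[Si](c2ccccc2)(c3ccccc3)C(C)(C)C)C(S(=O)(=O)c4ccccc4)C[C@H]1O | intermediate
30 | C14 2-methoxyprop-2-yl ether of 29 | C=C1CC/C=C(\C)CC[C@H](C(=C)C)[C@@H](O[Si](C)(C)C(C)(C)C)/C=C(/CO[Si](c2ccccc2)(c3ccccc3)C(C)(C)C)C(S(=O)(=O)c4ccccc4)C[C@H]1OC(C)(C)OC | intermediate
31 | (4E,10E,8R,9S,14R)-macrocycle with C12H2: C9 OTBS, C20 OTBDPS, C14 2-methoxyprop-2-yl ether | C=C1CC/C=C(\C)CC[C@H](C(=C)C)[C@@H](O[Si](C)(C)C(C)(C)C)/C=C(/CO[Si](c2ccccc2)(c3ccccc3)C(C)(C)C)CC[C@H]1OC(C)(C)OC | intermediate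
32 | macrocyclic C9,C20-diol, C14 2-methoxyprop-2-yl ether | C=C1CC/C=C(\C)CC[C@H](C(=C)C)[C@@H](O)/C=C(/CO)CC[C@H]1OC(C)(C)OC | intermediate
33 | macrocyclic C9,C20-diacetate, C14 2-methoxyprop-2-yl ether | C=C1CC/C=C(\C)CC[C@H](C(=C)C)[C@@H](OC(C)=O)/C=C(/COC(C)=O)CC[C@H]1OC(C)(C)OC | intermediate
34 | CNP0077636.1, (4E,10E,8R,9S,14R)-9-acetoxy-11-(acetoxymethyl)-5-methyl-1-methylidene-8-(prop-1-en-2-yl)cyclotetradeca-4,10-dien-14-ol (ring numbering of the plan) | C=C1CC/C=C(\C)CC[C@H](C(=C)C)[C@@H](OC(C)=O)/C=C(/COC(C)=O)CC[C@H]1O | target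

**Step count and risks**

Total step count: 23. Longest linear sequence: 16 steps (steps 1, 3–7 and 14–23; the eastern branch, steps 8–13 and 14–23, is equally long).

Steps most likely to fail:

1. Step 18 (macrocyclisation). Intermolecular alkylation, SN2′ attack of the carbanion on the methylidene carbon, or 1,4-elimination of the C9 silyloxy group from the C12 carbanion may outrun the 14-membered ring closure. The fallback replaces the epoxide by a primary iodide and sets out from diol 24. Selective iodination of the primary carbinol (I2, PPh3, imidazole, CH2Cl2, 0 °C) should give the open-chain C13 iodide with free C14 hydroxyl F1. Capping the hydroxyl of F1 with 2-methoxypropene and catalytic PPTS should give the open-chain C13 iodide C14 2-methoxyprop-2-yl ether F2. LiN(SiMe3)2 in THF at high dilution would then close the ring of F2 by intramolecular sulfone alkylation at C13, with no vinyl epoxide left to offer an SN2′ path. This gives 30 directly, where the route is rejoined.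

2. Step 14 (fragment union). Insufficient facial discrimination at the enal by the phosphoric acid, or erosion of the boronate E geometry, would give other C8/C9 diastereomers. The fallback changes from boron to chromium and sets out from allylic alcohol 10. An Appel reaction (CBr4, PPh3, CH2Cl2, 0 °C) should give the allylic bromide F3. F3 is then added to enal 20 under Nozaki–Hiyama–Kishi conditions (CrCl2, a chiral oxazoline–sulfonamide ligand, Et3N, THF). The allylchromium species reacts through its γ-carbon in a chair transition state, which gives the anti adduct, and the ligand on chromium selects the aldehyde face. The route is rejoined at 22.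

3. Step 20 (desulfonylation). Hydride delivery to C10 would transpose the double bond, and syn–anti isomerisation of the π-allyl complex would scramble the C10=C11 geometry. The fallback uses single-electron cleavage on the unprotected alcohol and sets out from 29. Sodium amalgam (Na/Hg) with Na2HPO4 in MeOH/THF at −20 °C cleaves the C–S bond, and the nearby free C14 hydroxyl can protonate the allyl anion at C12. This should give the desulfonylated 14-membered alcohol F4. Treatment of F4 with 2-methoxypropene and catalytic PPTS then returns to the route at 31.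

Further compounds
F1 | step 18 | open-chain C13 iodide with free (14S) hydroxyl: C9 OTBS, C20 OTBDPS, C12H2SO2Ph | C=C(CC/C=C(\C)CC[C@H](C(=C)C)[C@@H](O[Si](C)(C)C(C)(C)C)/C=C(/CO[Si](c1ccccc1)(c2ccccc2)C(C)(C)C)CS(=O)(=O)c3ccccc3)[C@H](O)CI
F2 | step 18 | open-chain C13 iodide C14 2-methoxyprop-2-yl ether: C9 OTBS, C20 OTBDPS, C12H2SO2Ph | C=C(CC/C=C(\C)CC[C@H](C(=C)C)[C@@H](O[Si](C)(C)C(C)(C)C)/C=C(/CO[Si](c1ccccc1)(c2ccccc2)C(C)(C)C)CS(=O)(=O)c3ccccc3)[C@H](OC(C)(C)OC)CI
F3 | step 14 | (4S)-4-[(5E,9E)-11-bromo-6,10-dimethylundeca-1,5,9-trien-2-yl]-2,2-dimethyl-1,3-dioxolane | C=C(CC/C=C(\C)CC/C=C(\C)CBr)[C@H]1COC(C)(C)O1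
F4 | step 20 | desulfonylated 14-membered (14R) alcohol: C9 OTBS, C20 OTBDPS, 4E, 10E | C=C1CC/C=C(\C)CC[C@H](C(=C)C)[C@@H](O[Si](C)(C)C(C)(C)C)/C=C(/CO[Si](c2ccccc2)(c3ccccc3)C(C)(C)C)CC[C@H]1O
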